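**Strategy.** The ring (numbered C1 carbonyl, C2=C3, C4, C5 carbinol, C6) is disconnected at C3–C4, the bond from the β-carbon of the enone to the CH2 next to the carbinol carbon. The feature used is that C5, a fully substituted carbinol, lies homoallylic to C2=C3 and 1,3 to the C1 oxygen of the cyclohexenone ring: C2–C3 is read as a terminal alkyne, C4=C5 as a 1,1-disubstituted alkene and the C5 hydroxyl as water. A gold-catalysed hydroxycyclization of an acyclic (S)-1,5-enyn-3-ol forms C3–C4, closes the six-membered ring, installs the tertiary alcohol and relays the C1 configuration to C5 in one operation; oxidation of C1 then erases the relay centre.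

Key step: step 4

Assumption: a half-chair transition state with the C1 hydroxyl pseudoequatorial fixes the sense of 1,3-induction in step 4 (cis-1,3-diol), which is why the (S)-carbinol is prepared in step 2.

Step 1
Reactants: 1 1-bromooctadecane; 2 3-chloro-2-(chloromethyl)prop-1-ene
Product: 4 2-(chloromethyl)henicos-1-ene, via octadecylmagnesium bromide 3 (not isolated)
Conditions: Mg, THF, reflux; then slow addition to 2 (3 equiv), Li2CuCl4 (3 mol%), THF, −20 °C to 0 °C
Reagents that add atoms: none
Why: Copper-catalysed allylic substitution of a Grignard reagent (Kumada-type coupling) on a symmetrical allylic dichloride, where SN2 and SN2′ paths give the same product and the excess of 2 should hold the reaction at monosubstitution.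

Step 2
Reactants: 4 2-(chloromethyl)henicos-1-ene; 5 (−)-B-methoxydiisopinocampheylborane (from (+)-α-pinene); 6 3-(trimethylsilyl)prop-2-ynal
Product: 10 (3S)-5-methylidene-1-(trimethylsilyl)tetracos-1-yn-3-ol, via allylmagnesium chloride 7 (not isolated), via allylborane 8 (not isolated), via borinate 9 (not isolated)
Conditions: Mg, THF, 0 °C; 5, Et2O, −78 °C to rt; 6, −78 °C; then 3 M NaOH, 30% H2O2, 0 °C
Reagents that add atoms: none
Why: Brown asymmetric allylboration through a chair Zimmerman–Traxler transition state, in which the (+)-α-pinene-derived isopinocampheyl groups direct the 2-substituted allyl group to the Si face of the ynal and so should set the (S)-carbinol (C1 of the later ring).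

Step 3
Reactants: 10 (3S)-5-methylidene-1-(trimethylsilyl)tetracos-1-yn-3-ol
Product: 11 (3S)-5-methylidenetetracos-1-yn-3-ol
Conditions: K2CO3, MeOH, rt
Reagents that add atoms: none
Why: Methoxide-mediated protodesilylation of an alkynylsilane, which should leave the carbinol and the alkene untouched.

Step 4
Reactants: 11 (3S)-5-methylidenetetracos-1-yn-3-ol
Product: 12 (1S,3S)-1-nonadecylcyclohex-4-ene-1,3-diol (cis-1,3-diol)
Conditions: [(2,4-tBu2C6H3O)3P]AuCl (3 mol%), AgSbF6 (3 mol%), H2O (10 equiv), 1,4-dioxane, 0 °C to rt; chromatography
Reagents that add atoms: water, O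
Why: The cationic monovalent gold phosphite complex π-activates the terminal alkyne, the 1,1-disubstituted alkene attacks the alkyne terminus through its CH2 carbon (C4 to C3) so that positive charge develops at the tertiary carbon C5, water adds to C5 anti to the new C–C bond, and protodeauration of the alkenylgold at C2 releases the C2=C3 double bond. The closest known reaction type is the gold-catalysed hydroxy- and alkoxycyclization of 1,n-enynes, here in the 6-endo mode known for 1,5-enynes that carry a 2-substituted alkene. The one ring is closed 6-endo-dig at the alkyne and 6-endo-trig at the alkene. The new stereocentre C5 is controlled by the C1 carbinol: in the half-chair transition state the C1 hydroxyl sits pseudoequatorial, the C19 chain becomes axial and water enters equatorially, which should give the cis-1,3-diol with C5 (S) from C1 (S); any trans isomer is a separable diastereomer and is removed here, before C1 is oxidised. The step needs 6-endo closure with water capture rather than cyclopropanation with 1,2-hydride shift to a bicyclo[3.1.0]hexanone or proton loss to cyclohexadienes; the tertiary cation at C5, the electron-poor phosphite ligand (cation-like rather than carbene-like intermediates) and excess water at low temperature are chosen to secure this.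

Step 5
Reactants: 12 (1S,3S)-1-nonadecylcyclohex-4-ene-1,3-diol
Product: 13 (5S)-5-hydroxy-5-nonadecylcyclohex-2-en-1-one
Conditions: activated MnO2 (excess), CH2Cl2, rt
Reagents that add atoms: none
Why: Chemoselective MnO2 oxidation of the secondary allylic alcohol, which removes the relay stereocentre, cannot touch the tertiary alcohol, and is neutral enough to avoid β-elimination of the C5 hydroxyl.

Compound list
1 | 1-bromooctadecane | CCCCCCCCCCCCCCCCCCBr | starting material
2 | 3-chloro-2-(chloromethyl)prop-1-ene | C=C(CCl)CCl | starting material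
3 | octadecylmagnesium bromide | CCCCCCCCCCCCCCCCCC[Mg]Br | intermediate (not isolated)
4 | 2-(chloromethyl)henicos-1-ene | CCCCCCCCCCCCCCCCCCCC(=C)CCl | intermediate
5 | (−)-B-methoxydiisopinocampheylborane, methoxybis[(1R,2S,3R,5R)-2,6,6-trimethylbicyclo[3.1.1]heptan-3-yl]borane | COB([C@@H]1C[C@@H]2C[C@H]([C@H]1C)C2(C)C)[C@@H]1C[C@@H]2C[C@H]([C@H]1C)C2(C)C | starting material
6 | 3-(trimethylsilyl)prop-2-ynal | C[Si](C)(C)C#CC=O | starting material
7 | (2-methylidenehenicosyl)magnesium chloride | CCCCCCCCCCCCCCCCCCCC(=C)C[Mg]Cl | intermediate (not isolated)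
8 | (2-methylidenehenicosyl)bis[(1R,2S,3R,5R)-2,6,6-trimethylbicyclo[3.1.1]heptan-3-yl]borane | CCCCCCCCCCCCCCCCCCCC(=C)CB([C@@H]1C[C@@H]2C[C@H]([C@H]1C)C2(C)C)[C@@H]1C[C@@H]2C[C@H]([C@H]1C)C2(C)C | intermediate (not isolated)
9 | (3S)-5-methylidene-1-(trimethylsilyl)tetracos-1-yn-3-yl bis[(1R,2S,3R,5R)-2,6,6-trimethylbicyclo[3.1.1]heptan-3-yl]borinate | C[Si](C)(C)C#C[C@@H](OB([C@@H]1C[C@@H]2C[C@H]([C@H]1C)C2(C)C)[C@@H]1C[C@@H]2C[C@H]([C@H]1C)C2(C)C)CC(=C)CCCCCCCCCCCCCCCCCCC | intermediate (not isolated)
10 | (3S)-5-methylidene-1-(trimethylsilyl)tetracos-1-yn-3-ol | C[Si](C)(C)C#C[C@@H](O)CC(=C)CCCCCCCCCCCCCCCCCCC | intermediate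
11 | (3S)-5-methylidenetetracos-1-yn-3-ol | C#C[C@@H](O)CC(=C)CCCCCCCCCCCCCCCCCCC | intermediate
12 | (1S,3S)-1-nonadecylcyclohex-4-ene-1,3-diol | CCCCCCCCCCCCCCCCCCC[C@]1(O)CC=C[C@@H](O)C1 | intermediate
13 | (5S)-5-hydroxy-5-nonadecylcyclohex-2-en-1-one | CCCCCCCCCCCCCCCCCCC[C@]1(O)CC=CC(=O)C1 | target

Total step count: 5. Longest linear sequence: 5 steps (1 to 13).

Steps most likely to fail

Step 4. The alkyne may attack the two alkene faces with little preference, so that facial selectivity is poor. The cyclised gold intermediate may also collapse by cyclopropane formation with 1,2-hydride shift, or lose a proton before water is captured. The fallback sets out from 11 and comes back at 12. It sets C5 by reagent control and closes the ring elsewhere. A hydroxyl-directed, catalyst-controlled epoxidation of the homoallylic alkene (Hf(OtBu)4, matched enantiomer of a C2-symmetric bishydroxamic acid ligand, cumene hydroperoxide, toluene) should give (2S)-1-[(2R)-2-nonadecyloxiran-2-yl]but-3-yn-2-ol F1. Vinylmagnesium bromide in excess with CuI should open the epoxide at its CH2 terminus to (3S,5S)-5-nonadecyloct-7-en-1-yne-3,5-diol F2, so that C3–C4 is now made between two molecules. Semihydrogenation of the alkyne (H2, Pd/CaCO3 poisoned with Pb(OAc)2, quinoline) should give (3S,5S)-5-nonadecylocta-1,7-diene-3,5-diol F3. Ring-closing metathesis with the second-generation Grubbs catalyst then closes the ring at C2=C3 and returns 12.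

Step 2. Enantioselectivity may erode in the allyl transfer to a small, linear ynal, and the allylmagnesium reagent may homocouple while it is formed. The fallback sets out from 4 and comes back at 10. It moves the stereo-defining event from C–C bond formation to a ketone reduction. A Barbier addition of 4 to 6 (Zn dust, THF/aq. NH4Cl) should give racemic 5-methylidene-1-(trimethylsilyl)tetracos-1-yn-3-ol F4. Oxidation with Dess–Martin periodinane (NaHCO3, CH2Cl2) should give 5-methylidene-1-(trimethylsilyl)tetracos-1-yn-3-one F5. Noyori asymmetric transfer hydrogenation of the ynone (RuCl[(S,S)-TsDPEN](p-cymene), iPrOH, rt, no added base) should return 10.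

Step 1. The dichloride may be substituted twice and the alkyl Grignard reagent may homocouple. The fallback sets out from 1 and comes back at 4. It builds the 2-substituted allyl unit by alkylation instead of allylic substitution. Dilithiated 2-methylprop-2-en-1-ol (n-BuLi, 2 equiv, TMEDA) is alkylated at carbon with 1 to give 2-methylidenehenicosan-1-ol F6. Corey–Kim chlorination (N-chlorosuccinimide, Me2S, CH2Cl2, −20 °C to 0 °C) converts the allylic alcohol into 4.

Further compounds
F1 | step 4 | (2S)-1-[(2R)-2-nonadecyloxiran-2-yl]but-3-yn-2-ol | C#C[C@@H](O)C[C@]1(CCCCCCCCCCCCCCCCCCC)CO1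
F2 | step 4 | (3S,5S)-5-nonadecyloct-7-en-1-yne-3,5-diol | CCCCCCCCCCCCCCCCCCC[C@](O)(CC=C)C[C@H](O)C#C
F3 | step 4 | (3S,5S)-5-nonadecylocta-1,7-diene-3,5-diol | CCCCCCCCCCCCCCCCCCC[C@](O)(CC=C)C[C@H](O)C=C
F4 | step 2 | rac-5-methylidene-1-(trimethylsilyl)tetracos-1-yn-3-ol | C[Si](C)(C)C#CC(O)CC(=C)CCCCCCCCCCCCCCCCCCC
F5 | step 2 | 5-methylidene-1-(trimethylsilyl)tetracos-1-yn-3-one | C[Si](C)(C)C#CC(=O)CC(=C)CCCCCCCCCCCCCCCCCCC
F6 | step 1 | 2-methylidenehenicosan-1-ol | CCCCCCCCCCCCCCCCCCCC(=C)CO
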